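**Plan**
- Chain numbering: C1=C2 vinyl, C3 carbinol, C4, C5, C6 ring CH, C7 bridgehead C(CH3)–O, C8 and C9 ring CH2, C10 bridgehead CH–O, C11 quaternary carbon, C12, C13, C14 CHBr, C15 C(CH3)2Cl. The target is 3S,6S,7S,10R,11S,14S.
- Enabling feature: in cyclohexane ring A (C6–C7–C8–C9–C10–C11) the ether oxygen sits on C10, next to quaternary C11 and 1,4 to tertiary C7. This is the imprint of a C10–C11 oxirane opened at C11 by a C6=C7 alkene, with the C7 cation caught by the same oxygen (ring B: O–C7–C8–C9–C10).
- Retrosynthesis: O–C7 and C6–C11 are cut together, which gives an acyclic epoxy diene that is an isomer of the silylated target. Then C10=C11 (Wittig), C11–C12 (ylide alkylation), C7–C8 (Negishi) and C6=C7 (Stork–Zhao) are cut.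
- Forward: the C20 chain is joined first. Ring A and then ring B close in one flask, and desilylation ends the route.
- Stereochemistry: C3 comes from (S)-linalool, C14 from a catalytic enantioselective bromochlorination, and C10 from a Sharpless epoxidation. C11 (inversion), C6 (chair, 6Z alkene) and C7 (bridge geometry) follow in the cyclisation.

Key step: step 13

Assumption: (S)-(+)-linalool (coriandrol) of high enantiomeric purity is taken as a commercial starting material.

Step 1
Reactants: 1 (S)-(+)-linalool
Product: 2 triethyl{[(3S)-3,7-dimethylocta-1,6-dien-3-yl]oxy}silane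
Conditions: Et3SiOTf, 2,6-lutidine, CH2Cl2, 0 °C
Reagents that add atoms: triethylsilyl trifluoromethanesulfonate, CC[Si](CC)(CC)OS(=O)(=O)C(F)(F)F
Why: Silyl ether protection with a silyl triflate and a hindered pyridine base silylates even tertiary alcohols, leaves C3 untouched, and the bulky ether later keeps this oxygen out of the cationic step.

Step 2
Reactants: 2 triethylsilyl ether of linalool
Product: 4 (4S)-4-methyl-4-(triethylsilyloxy)hex-5-enal, via secondary ozonide 3 (not isolated)
Conditions: O3 (to the Sudan Red 7B end point), CH2Cl2, −78 °C; then Me2S, −78 °C to rt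
Reagents that add atoms: ozone, [O-][O+]=O
Why: Chemoselective ozonolysis should work because ozone adds much faster to the electron-rich trisubstituted alkene than to the hindered monosubstituted vinyl group, so titration to a dye end point and reductive work-up should cleave only the C6=C7 bond of 2.

Step 3
Reactants: 4 (4S)-4-methyl-4-(triethylsilyloxy)hex-5-enal
Product: 5 (3S,6Z)-7-iodo-3-methyl-3-(triethylsilyloxy)octa-1,6-diene
Conditions: EtPPh3I, n-BuLi, THF, rt; I2, −78 °C; NaN(SiMe3)2, −20 °C; then 4, −78 °C
Reagents that add atoms: ethyltriphenylphosphonium iodide, CC[P+](c1ccccc1)(c1ccccc1)c1ccccc1.[I-]; iodine, II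
Why: In the Stork–Zhao olefination the non-stabilised α-iodo ylide adds to the unbranched aldehyde under kinetic control through the cis-oxaphosphetane, which places iodine cis to the C5 chain (Z), the geometry that later sets C6.

Step 4
Reactants: 5 (3S,6Z)-7-iodo-3-methyl-3-(triethylsilyloxy)octa-1,6-diene
Product: 6 ethyl (4Z,8S)-4,8-dimethyl-8-(triethylsilyloxy)deca-4,9-dienoate
Conditions: BrZnCH2CH2CO2Et, Pd(PPh3)4 (5 mol %), THF, 40 °C
Reagents that add atoms: (3-ethoxy-3-oxopropyl)zinc bromide, CCOC(=O)CC[Zn]Br
Why: In the Negishi coupling, oxidative addition of zerovalent palladium into the alkenyl iodide and reductive elimination both go with retention, so the zinc homoenolate carbon (C8) takes the place of iodine, the 6Z alkene is kept, and ester and silyl ether are inert to the organozinc.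

Step 5
Reactants: 6 ethyl (4Z,8S)-4,8-dimethyl-8-(triethylsilyloxy)deca-4,9-dienoate
Product: 7 (4Z,8S)-4,8-dimethyl-8-(triethylsilyloxy)deca-4,9-dienal
Conditions: i-Bu2AlH (1.05 equiv), toluene, −78 °C; aq. potassium sodium tartrate
Reagents that add atoms: none
Why: In this partial ester reduction with i-Bu2AlH the tetrahedral aluminium hemiacetal is stable at −78 °C until work-up, so the reduction should stop at the C10 aldehyde.

Step 6
Reactants: 8 4-methylpent-3-en-1-ol
Product: 9 (3S)-3-bromo-4-chloro-4-methylpentan-1-ol
Conditions: NBS, ClTi(OiPr)3, chiral tridentate salicylaldimine–amino alcohol (Schiff base) ligand (20 mol %, the antipode that gives the S bromide), hexanes, −20 °C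
Reagents that add atoms: N-bromosuccinimide, O=C1CCC(=O)N1Br; chlorotitanium triisopropoxide, CC(C)O[Ti](Cl)(OC(C)C)OC(C)C
Why: In the titanium–Schiff base catalysed enantioselective bromochlorination of allylic and homoallylic alcohols, the titanium alkoxide of 8 holds the alkene in the chiral pocket, NBS forms the bromonium ion on one face, and titanium-bound chloride opens it anti at the tertiary carbon, which sets C14 as S.

Step 7
Reactants: 9 (3S)-3-bromo-4-chloro-4-methylpentan-1-ol
Product: 10 (3S)-3-bromo-4-chloro-4-methylpentyl trifluoromethanesulfonate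
Conditions: Tf2O, 2,6-lutidine, CH2Cl2, −78 °C
Reagents that add atoms: trifluoromethanesulfonic anhydride, O=S(=O)(OS(=O)(=O)C(F)(F)F)C(F)(F)F
Why: O-triflation of a primary alcohol at low temperature with a non-nucleophilic base touches no bond at C14, and the triflate is used at once.

Step 8
Reactants: 10 (3S)-3-bromo-4-chloro-4-methylpentyl trifluoromethanesulfonate; 11 methyl (triphenylphosphoranylidene)acetate (2.1 equiv)
Product: 13 methyl (5S)-5-bromo-6-chloro-6-methyl-2-(triphenyl-λ5-phosphanylidene)heptanoate, via phosphonium triflate 12 (not isolated)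
Conditions: CH2Cl2, 0 °C to rt
Reagents that add atoms: none
Why: This is C-alkylation of an ester-stabilised ylide followed by transylidation: one equivalent of 11 displaces the primary triflate (C11–C12 bond), the second deprotonates salt 12, and the neopentyl-type secondary bromide and the tertiary chloride are too hindered to compete.

Step 9
Reactants: 7 (4Z,8S)-4,8-dimethyl-8-(triethylsilyloxy)deca-4,9-dienal; 13 substituted ylide
Product: 14 methyl (2E,6Z,10S)-2-[(3S)-3-bromo-4-chloro-4-methylpentyl]-6,10-dimethyl-10-(triethylsilyloxy)dodeca-2,6,11-trienoate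
Conditions: toluene, 80 °C
Reagents that add atoms: none
Why: A Wittig olefination with an α-substituted ester-stabilised ylide gives the E enoate (ester trans to C9), so the bromochloro chain ends cis to C9 as C11 of the target demands, and the neutral medium spares halides, silyl ether and the 6Z alkene.

Step 10
Reactants: 14 E enoate
Product: 15 (2E,6Z,10S)-2-[(3S)-3-bromo-4-chloro-4-methylpentyl]-6,10-dimethyl-10-(triethylsilyloxy)dodeca-2,6,11-trien-1-ol
Conditions: i-Bu2AlH (2.5 equiv), CH2Cl2, −78 °C; aq. potassium sodium tartrate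
Reagents that add atoms: none
Why: 1,2-Reduction of the enoate with i-Bu2AlH at −78 °C gives the allylic alcohol without touching the alkyl halides or either alkene geometry.

Step 11
Reactants: 15 allylic alcohol
Product: 16 {(2R,3R)-2-[(3S)-3-bromo-4-chloro-4-methylpentyl]-3-[(3Z,7S)-3,7-dimethyl-7-(triethylsilyloxy)nona-3,8-dien-1-yl]oxiran-2-yl}methanol
Conditions: Ti(OiPr)4 (10 mol %), D-(−)-diisopropyl tartrate (12 mol %), t-BuOOH, 4 Å molecular sieves, CH2Cl2, −20 °C
Reagents that add atoms: tert-butyl hydroperoxide, CC(C)(C)OO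
Why: In the Sharpless asymmetric epoxidation only the allylic alkene is bound to titanium, so C6=C7 and the vinyl group stay intact, and D-(−)-tartrate delivers oxygen under catalyst control to the face of this 2,3E-disubstituted allylic alcohol that gives the 2R,3R oxirane (C10 R, C9 cis to C12).

Step 12
Reactants: 16 epoxy alcohol
Product: 18 (2S,3R)-2-[(3S)-3-bromo-4-chloro-4-methylpentyl]-3-[(3Z,7S)-3,7-dimethyl-7-(triethylsilyloxy)nona-3,8-dien-1-yl]-2-methyloxirane, via epoxy triflate 17 (not isolated)
Conditions: Tf2O (1.05 equiv), 2,6-lutidine, CH2Cl2, −78 °C; then LiBHEt3, THF, −78 to −40 °C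
Reagents that add atoms: none
Why: This is sulfonate activation followed by SN2 hydride displacement: the primary triflate 17 should react with LiBHEt3 far faster than the trisubstituted oxirane or the neopentyl-type secondary bromide, the by-product BEt3 does not hydroborate, and no stereocentre is touched (the C11 descriptor changes by priority only).

Step 13
Reactants: 18 epoxy diene
Product: 20 triethylsilyl ether of the target, via cyclohexyl cation zwitterion 19 (not isolated)
Conditions: BF3·OEt2 (0.3 equiv), CH2Cl2, −78 °C; Et3N quench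
Reagents that add atoms: none
Why: BF3 binds the oxirane oxygen, the C6=C7 π bond attacks the tertiary C11 from the back of the C11–O bond (closure of ring A, 6-endo with respect to both oxirane and alkene), and the tertiary C7 cation of 19 is then caught across the ring by the C10 alkoxytrifluoroborate oxygen (transannular 1,4-capture), which closes the five-membered ring B as the last ring and releases BF3. The closest known reaction type is the Lewis acid cyclisation of 6,7-epoxygeranyl derivatives and related epoxy polyenes, the presumed biosynthetic mode, in which 7-oxabicyclo[2.2.1]heptanes arise by this same oxygen termination. C10 keeps its Sharpless-derived configuration, C11 is set by inversion so that the chain cis to C9 in the oxirane ends syn to the oxygen bridge, C6 is set by the chair transition state in which the 6Z geometry forces the C5 chain axial and hence trans to the equatorial C10–O bond, and C7 has no freedom because the oxygen can reach only one face. Once the C10 end of the ring flips, both long chains of 19 are equatorial and the oxygen is axial, 1,4 to the empty orbital, which should favour ether closure over proton loss. The step needs opening at C11 rather than C10 (tertiary against secondary cation character), attack by C6=C7 rather than by the vinyl group (trisubstituted against monosubstituted, and only the former gives a six-membered ring), and no reaction from the C3 oxygen or the halogens (bulky tertiary silyl ether, inductively deactivated vicinal Br/Cl, −78 °C, no external base or nucleophile).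

Step 14
Reactants: 20 triethylsilyl ether of the target
Product: 21 (3S)-5-{(1S,2S,3S,4R)-3-[(3S)-3-bromo-4-chloro-4-methylpentyl]-1,3-dimethyl-7-oxabicyclo[2.2.1]heptan-2-yl}-3-methylpent-1-en-3-ol
Conditions: HF·pyridine, pyridine, THF, 0 °C
Reagents that add atoms: none
Why: Fluoride-driven silyl ether cleavage in pyridine-buffered HF is mild enough to avoid ionisation of the tertiary allylic alcohol and E2 loss of HBr or HCl.

**Compound list**
1 | (S)-(+)-linalool | C=C[C@@](C)(O)CCC=C(C)C | starting material
2 | triethyl{[(3S)-3,7-dimethylocta-1,6-dien-3-yl]oxy}silane | C=C[C@@](C)(O[Si](CC)(CC)CC)CCC=C(C)C | intermediate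
3 | secondary ozonide of 2 (1,2,4-trioxolane, epimers at the ring CH) | C=C[C@@](C)(O[Si](CC)(CC)CC)CCC1OOC(C)(C)O1 | intermediate
4 | (4S)-4-methyl-4-(triethylsilyloxy)hex-5-enal | C=C[C@@](C)(O[Si](CC)(CC)CC)CCC=O | intermediate
5 | (3S,6Z)-7-iodo-3-methyl-3-(triethylsilyloxy)octa-1,6-diene | C=C[C@@](C)(O[Si](CC)(CC)CC)CC/C=C(/C)I | intermediate
6 | ethyl (4Z,8S)-4,8-dimethyl-8-(triethylsilyloxy)deca-4,9-dienoate | C=C[C@@](C)(O[Si](CC)(CC)CC)CC/C=C(/C)CCC(=O)OCC | intermediate
7 | (4Z,8S)-4,8-dimethyl-8-(triethylsilyloxy)deca-4,9-dienal | C=C[C@@](C)(O[Si](CC)(CC)CC)CC/C=C(/C)CCC=O | intermediate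
8 | 4-methylpent-3-en-1-ol | CC(C)=CCCO | starting material
9 | (3S)-3-bromo-4-chloro-4-methylpentan-1-ol | OCC[C@H](Br)C(C)(C)Cl | intermediate
10 | (3S)-3-bromo-4-chloro-4-methylpentyl trifluoromethanesulfonate | O=S(=O)(OCC[C@H](Br)C(C)(C)Cl)C(F)(F)F | intermediate
11 | methyl (triphenylphosphoranylidene)acetate | COC(=O)C=P(c1ccccc1)(c1ccccc1)c1ccccc1 | starting material
12 | [(5S)-5-bromo-6-chloro-1-methoxy-6-methyl-1-oxoheptan-2-yl]triphenylphosphonium triflate (epimers at C2) | COC(=O)C(CC[C@H](Br)C(C)(C)Cl)[P+](c1ccccc1)(c1ccccc1)c1ccccc1.[O-]S(=O)(=O)C(F)(F)F | intermediate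
13 | methyl (5S)-5-bromo-6-chloro-6-methyl-2-(triphenyl-λ5-phosphanylidene)heptanoate | COC(=O)C(CC[C@H](Br)C(C)(C)Cl)=P(c1ccccc1)(c1ccccc1)c1ccccc1 | intermediate
14 | methyl (2E,6Z,10S)-2-[(3S)-3-bromo-4-chloro-4-methylpentyl]-6,10-dimethyl-10-(triethylsilyloxy)dodeca-2,6,11-trienoate | C=C[C@@](C)(O[Si](CC)(CC)CC)CC/C=C(/C)CC/C=C(/C(=O)OC)CC[C@H](Br)C(C)(C)Cl | intermediate
15 | (2E,6Z,10S)-2-[(3S)-3-bromo-4-chloro-4-methylpentyl]-6,10-dimethyl-10-(triethylsilyloxy)dodeca-2,6,11-trien-1-ol | C=C[C@@](C)(O[Si](CC)(CC)CC)CC/C=C(/C)CC/C=C(/CO)CC[C@H](Br)C(C)(C)Cl | intermediate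
16 | {(2R,3R)-2-[(3S)-3-bromo-4-chloro-4-methylpentyl]-3-[(3Z,7S)-3,7-dimethyl-7-(triethylsilyloxy)nona-3,8-dien-1-yl]oxiran-2-yl}methanol | C=C[C@@](C)(O[Si](CC)(CC)CC)CC/C=C(/C)CC[C@H]1O[C@@]1(CO)CC[C@H](Br)C(C)(C)Cl | intermediate
17 | trifluoromethanesulfonate of 16 | C=C[C@@](C)(O[Si](CC)(CC)CC)CC/C=C(/C)CC[C@H]1O[C@@]1(COS(=O)(=O)C(F)(F)F)CC[C@H](Br)C(C)(C)Cl | intermediate
18 | (2S,3R)-2-[(3S)-3-bromo-4-chloro-4-methylpentyl]-3-[(3Z,7S)-3,7-dimethyl-7-(triethylsilyloxy)nona-3,8-dien-1-yl]-2-methyloxirane | C=C[C@@](C)(O[Si](CC)(CC)CC)CC/C=C(/C)CC[C@H]1O[C@@]1(C)CC[C@H](Br)C(C)(C)Cl | intermediate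
19 | monocyclic zwitterion (ring A closed, C7 cation, C10 alkoxytrifluoroborate) | C=C[C@@](C)(O[Si](CC)(CC)CC)CC[C@H]1[C@](C)(CC[C@H](Br)C(C)(C)Cl)[C@H](O[B-](F)(F)F)CC[C+]1C | intermediate
20 | triethylsilyl ether of 21 | C=C[C@@](C)(O[Si](CC)(CC)CC)CC[C@H]1[C@](C)(CC[C@H](Br)C(C)(C)Cl)[C@H]2CC[C@]1(C)O2 | intermediate
21 | (3S)-5-{(1S,2S,3S,4R)-3-[(3S)-3-bromo-4-chloro-4-methylpentyl]-1,3-dimethyl-7-oxabicyclo[2.2.1]heptan-2-yl}-3-methylpent-1-en-3-ol | C=C[C@@](C)(O)CC[C@H]1[C@](C)(CC[C@H](Br)C(C)(C)Cl)[C@H]2CC[C@]1(C)O2 | target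

**Total step count:** 14 steps.
**Longest linear sequence:** 11 steps (1 to 21 through steps 1–5 and 9–14).

**Steps most likely to fail**

1. Step 13. Loss of a proton from the C7 cation, or a 1,2-hydride shift at the opened oxirane, may overtake capture by oxygen, and a boat-like folding may erode control at C6.
   - The fallback sets out from 18 and comes back at 20 by uncoupling the two ring closures.
   - 18 is treated with MeAlCl2 in CH2Cl2 at −78 °C. The aluminium alkoxide is a poor nucleophile there, so the cation is expected to shed a C8 proton. This gives the cyclohexenol F1 (C7=C8 alkene, free C10 hydroxyl; C6, C10 and C11 as in 20).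
   - A catalytic amount of p-toluenesulfonic acid in CH2Cl2 then reprotonates the alkene at C8 and the axial hydroxyl closes the oxygen bridge. This is the acid-catalysed transannular hydroalkoxylation known from the conversion of terpinen-4-ol into 1,4-cineole.
   - Proton loss is reversible under these conditions, so the bicyclic ether should be the sink.

2. Step 6. Capture of the bromonium ion by the free hydroxyl group (bromoetherification) may compete. Facial discrimination may also be weaker, because the anchoring oxygen is one carbon further from the alkene than in an allylic alcohol. An erosion at C14 cannot be corrected later.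
   - The fallback sets out from 8 and comes back at 9. It replaces the asymmetric halogenation with stereospecific substitutions.
   - 8 is silylated (t-BuPh2SiCl, imidazole) to the silyl ether F2.
   - Shi epoxidation (D-fructose-derived ketone, KHSO5, K2CO3 buffer) gives the R oxirane F3.
   - Li2NiBr4 in THF opens it by SN2 attack of bromide at the secondary carbon, with inversion, to the S bromohydrin F4.
   - SOCl2 exchanges the tertiary hydroxyl for chloride through the bridged bromonium ion, which leaves the bromine-bearing carbon unchanged, to give the silylated bromochloride F5.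
   - HF·pyridine frees 9.

3. Step 3. Thermal decay and iodine scrambling of the α-iodo ylide and incomplete Z control are possible. Any leak in alkene geometry is passed on to C6 in step 13.
   - The fallback sets out from 4 and comes back at 6, so it replaces steps 3 and 4.
   - Still–Gennari olefination of 4 with methyl 2-[bis(2,2,2-trifluoroethoxy)phosphoryl]propanoate (KN(SiMe3)2, 18-crown-6, THF, −78 °C) gives the Z enoate F6, whose ester carbon is C8.
   - i-Bu2AlH reduces it to the allylic alcohol F7, and CBr4/PPh3 gives the allylic bromide F8.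
   - The lithium enolate of ethyl acetate (LiN(iPr)2, THF, −78 °C) displaces bromide at C8 with retention of the alkene geometry to give 6.

**Further compounds**
F1 | step 13 | cyclohexenol: (1R,2S,3R)-2-[(3S)-3-bromo-4-chloro-4-methylpentyl]-2,4-dimethyl-3-[(3S)-3-methyl-3-(triethylsilyloxy)pent-4-en-1-yl]cyclohex-4-en-1-ol | C=C[C@@](C)(O[Si](CC)(CC)CC)CC[C@H]1[C@](C)(CC[C@H](Br)C(C)(C)Cl)[C@H](O)CC=C1C
F2 | step 6 | tert-butyl[(4-methylpent-3-en-1-yl)oxy]diphenylsilane | CC(C)=CCCO[Si](c1ccccc1)(c1ccccc1)C(C)(C)C
F3 | step 6 | tert-butyl{2-[(2R)-3,3-dimethyloxiran-2-yl]ethoxy}diphenylsilane | CC1(C)O[C@@H]1CCO[Si](c2ccccc2)(c2ccccc2)C(C)(C)C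
F4 | step 6 | (3S)-3-bromo-5-[(tert-butyldiphenylsilyl)oxy]-2-methylpentan-2-ol | CC(C)(C)[Si](OCC[C@H](Br)C(C)(C)O)(c1ccccc1)c1ccccc1
F5 | step 6 | {[(3S)-3-bromo-4-chloro-4-methylpentyl]oxy}(tert-butyl)diphenylsilane | CC(C)(C)[Si](OCC[C@H](Br)C(C)(C)Cl)(c1ccccc1)c1ccccc1
F6 | step 3 | methyl (2Z,6S)-2,6-dimethyl-6-(triethylsilyloxy)octa-2,7-dienoate | C=C[C@@](C)(O[Si](CC)(CC)CC)CC/C=C(/C)C(=O)OC
F7 | step 3 | (2Z,6S)-2,6-dimethyl-6-(triethylsilyloxy)octa-2,7-dien-1-ol | C=C[C@@](C)(O[Si](CC)(CC)CC)CC/C=C(/C)CO
F8 | step 3 | (3S,6Z)-8-bromo-3,7-dimethyl-3-(triethylsilyloxy)octa-1,6-diene | C=C[C@@](C)(O[Si](CC)(CC)CC)CC/C=C(/C)CBr
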